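**Plan**
- Ret­ro­syn­the­sis: the two aryl–CHO bonds and the three phenolic O–H groups lead back to a 2,4,6-trimethoxyphenyl group; C7–C11 (isopropenyl) and C10–C14 (methyl) lead back to a hydroazulene-7,10-dione; C1–C10 and C5–C6 are cut (with C6–C10 rejoined) to a C1=C5 cyclopentene and cyclopentane-1,3-dione; C4–C1′ and C1′–aryl are cut to 2-methylcyclopentane-1,3-dione, isovaleraldehyde and 1,3,5-trimethoxybenzene.
- Enabling feature: in the seven-membered ring the carbinol carbon C10 and the isopropenyl-bearing C7 are 1,4-related (C10–C9–C8–C7) and flank the C1–C5 fusion bond through C6. This is the pattern left when cyclopentane-1,3-dione is inserted across a C1=C5 double bond by [2+2] addition and retro-aldol opening.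
- Forward order: aryl–C1′ and C1′–C4 are joined on a five-membered dione, which is trimmed to the cyclopentene (steps 1–7); the seven-membered ring is made in step 8; C10, then C7, then the arene are finished (steps 9–18).
- Stereochemistry: C4 and the absolute configuration come from a CBS desymmetrising reduction of the racemic dione, which turns its two enantiomers into separable C1′-epimeric ketols, and the one with the required C4/C1′ relationship is carried on. C5 comes from addition anti to the benzylic branch and C1 from equilibration in step 8; C10 from α-face epoxidation; C7 from hydroxyl-directed hydrogenation.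

Key step: step 8

Remark: guaiane numbering is used for the hydroazulenes (C1/C5 ring fusion, C4 quaternary, C1′ benzylic; α = face of H-1, β = face of H-5). Compounds 4 and 6 are racemic and every later compound is a single enantiomer. CIP labels at C4/C1′ change between some intermediates only through priority changes. Compounds 1, 2, 5 and 13 are taken as commercial.

Step 1
Reactants: 1 1,3,5-trimethoxybenzene; 2 3-methylbutanal (isovaleraldehyde)
Product: 4 rac-3-methyl-1-(2,4,6-trimethoxyphenyl)butan-1-ol, via 2,4,6-trimethoxyphenyllithium 3 (not isolated)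
Conditions: n-BuLi, THF, 0 °C to rt; then 2, −78 °C; H2O
Reagents that add atoms: none
Why: Directed ortho-lithiation of the arene between two methoxy groups and 1,2-addition of the aryllithium to the aldehyde give the benzylic alcohol as a racemate, which suffices because this centre is ionised in step 2.

Step 2
Reactants: 4 rac-3-methyl-1-(2,4,6-trimethoxyphenyl)butan-1-ol; 5 2-methylcyclopentane-1,3-dione
Product: 6 rac-2-methyl-2-[3-methyl-1-(2,4,6-trimethoxyphenyl)butyl]cyclopentane-1,3-dione
Conditions: TsOH·H2O (10 mol%), MeCN, 50 °C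
Reagents that add atoms: none
Why: Acid-catalysed dehydrative SN1 alkylation (Friedel–Crafts-type substitution of a benzylic alcohol by a 1,3-dicarbonyl): ionisation gives the strongly stabilised 2,4,6-trimethoxybenzylic cation, which is captured at C2 of the enolised dione, and because O-alkylation and elimination to the styrene are reversible under acid the C-alkylated quaternary product should accumulate as the racemate.

Step 3
Reactants: 6 rac-2-methyl-2-[3-methyl-1-(2,4,6-trimethoxyphenyl)butyl]cyclopentane-1,3-dione
Product: 7 (2S,3S)-3-hydroxy-2-methyl-2-[(1S)-3-methyl-1-(2,4,6-trimethoxyphenyl)butyl]cyclopentan-1-one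
Conditions: (R)-2-methyl-CBS-oxazaborolidine (0.3 equiv), catecholborane, PhNEt2, toluene, −60 °C; chromatography
Reagents that add atoms: none
Why: Corey–Bakshi–Shibata desymmetrisation: the catalyst fixes the carbinol as S and hydride enters anti to the bulky benzylic branch, so in each enantiomer of 6 only the carbonyl meeting both demands is reduced, which sets the quaternary centre as S, converts (S)-6 into 7 and (R)-6 into the C1′-epimer of 7, a diastereomer that is removed by chromatography and not carried on (divergent reaction of a racemate).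

Step 4
Reactants: 7 (2S,3S)-3-hydroxy-2-methyl-2-[(1S)-3-methyl-1-(2,4,6-trimethoxyphenyl)butyl]cyclopentan-1-one
Product: 8 O-{(1S,2S)-2-methyl-2-[(1S)-3-methyl-1-(2,4,6-trimethoxyphenyl)butyl]-3-oxocyclopentyl} 1H-imidazole-1-carbothioate
Conditions: 1,1'-thiocarbonyldiimidazole, DMAP (cat.), ClCH2CH2Cl, 70 °C
Reagents that add atoms: 1,1'-thiocarbonyldiimidazole, S=C(n1ccnc1)n1ccnc1
Why: Thioacylation of the secondary alcohol under neutral conditions prepares the Barton–McCombie substrate without the strong base of xanthate formation, which would provoke retro-aldol opening of the β-hydroxy ketone.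

Step 5
Reactants: 8 O-{(1S,2S)-2-methyl-2-[(1S)-3-methyl-1-(2,4,6-trimethoxyphenyl)butyl]-3-oxocyclopentyl} 1H-imidazole-1-carbothioate
Product: 9 (2R)-2-methyl-2-[(1S)-3-methyl-1-(2,4,6-trimethoxyphenyl)butyl]cyclopentan-1-one
Conditions: Bu3SnH (3 equiv), AIBN (cat.), toluene, 110 °C
Reagents that add atoms: none
Why: Barton–McCombie deoxygenation: the stannyl radical adds to the thiocarbonyl group, the C–O bond fragments and the secondary radical is reduced by the stannane (used concentrated so that hydrogen transfer outruns β-scission), which removes the carbinol centre and leaves the quaternary and benzylic centres untouched (the label at C2 becomes R only through a priority change).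

Step 6
Reactants: 9 (2R)-2-methyl-2-[(1S)-3-methyl-1-(2,4,6-trimethoxyphenyl)butyl]cyclopentan-1-one
Product: 10 (E)-4-methylbenzenesulfonylhydrazone of 9
Conditions: TsNHNH2, EtOH, 70 °C
Reagents that add atoms: 4-methylbenzenesulfonohydrazide, Cc1ccc(cc1)S(=O)(=O)NN
Why: Condensation of the ketone with the sulfonyl hydrazide gives the hydrazone needed for the Shapiro reaction, the N–N bond lying anti to the quaternary carbon and syn to the only α-methylene group.

Step 7
Reactants: 10 (E)-4-methylbenzenesulfonylhydrazone of 9
Product: 12 (3S)-3-methyl-3-[(1R)-3-methyl-1-(2,4,6-trimethoxyphenyl)butyl]cyclopent-1-ene, via cyclopentenyllithium 11 (not isolated)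
Conditions: n-BuLi (3 equiv), TMEDA, THF, −78 °C to rt; H2O
Reagents that add atoms: none
Why: Shapiro reaction: double deprotonation (N–H and the syn α-CH2), loss of sulfinate and dinitrogen give vinyllithium 11, whose protonation places the double bond unambiguously between the former carbonyl carbon (C5) and C1 because the other α-position is quaternary, and any lithiation of the arene is undone by the quench.

Step 8
Reactants: 12 (3S)-3-methyl-3-[(1R)-3-methyl-1-(2,4,6-trimethoxyphenyl)butyl]cyclopent-1-ene; 13 cyclopentane-1,3-dione (reacting as its enol 3-hydroxycyclopent-2-en-1-one)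
Product: 16 trans-fused (1R,4S,5S)-4-methyl-4-[(1R)-3-methyl-1-(2,4,6-trimethoxyphenyl)butyl]perhydroazulene-7,10-dione, via cyclobutanol photoadduct 14 (not isolated), via cis-fused diketone 15 (not isolated)
Conditions: 13 (5 equiv), hν (Hg lamp, Pyrex, > 300 nm), MeCN/MeOH, rt; then K2CO3, MeOH, rt
Reagents that add atoms: none
Why: Excitation of the enol of 13 and intersystem crossing give a triplet enone that adds stepwise through a 1,4-biradical to the C1=C5 bond of 12, forming C1–C10 and C5–C6 and closing the cis-fused cyclobutanol 14, whose β-hydroxy ketone unit then undergoes retro-aldol cleavage of C6–C10 to the cycloheptane-7,10-dione 15; this is the de Mayo reaction, the closest known case being the addition of enolised cyclic 1,3-diones to cycloalkenes. The only ring closed directly is the four-membered one (recombination of the 1,4-biradical), and the seven-membered ring then arises by fragmentation of the bond shared by the four- and five-membered rings (two-carbon ring expansion) and not by a cyclisation. C5 is set by approach of the enone to the α face of 12, syn to the C4 methyl group and anti to the bulky aryl-bearing branch on the quaternary carbon. C1 is first formed cis by the suprafacial addition and is then epimerised through the C10 enolate by K2CO3 to the trans ring fusion, expected to be the more stable arrangement. The step needs one orientation (carbinol carbon to C1, CH carbon to C5), which the substrate should secure sterically, because the fully substituted enol carbon can close only onto the unencumbered C1, whereas a biradical that must join it to C5 next to the quaternary centre should revert. It also needs light to reach only the enone, which the Pyrex cut-off outside the absorption of the trimethoxyarene should provide.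

Step 9
Reactants: 16 trans-fused (1R,4S,5S)-4-methyl-4-[(1R)-3-methyl-1-(2,4,6-trimethoxyphenyl)butyl]perhydroazulene-7,10-dione
Product: 17 7-(ethylene ketal) of 16 (C10 ketone free)
Conditions: HOCH2CH2OH, PPTS (cat.), benzene, reflux (−H2O)
Reagents that add atoms: ethylene glycol, OCCO
Why: Acid-catalysed ketalisation is selective for the C7 carbonyl, flanked by two methylene groups, over the C10 carbonyl, shielded by the adjacent ring-fusion methine, so that C10 can be elaborated first.

Step 10
Reactants: 17 7-(ethylene ketal) of 16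
Product: 18 (1R,4S,5S)-7,7-ethylenedioxy-10-methylidene hydroazulene
Conditions: Ph3PCH3Br, KOtBu, toluene, 80 °C
Reagents that add atoms: methyltriphenylphosphonium bromide, C[P+](c1ccccc1)(c1ccccc1)c1ccccc1.[Br-]
Why: Wittig methylenation of the hindered C10 ketone with methylenetriphenylphosphorane at elevated temperature, C1 being enolisable but already in the thermodynamically preferred trans configuration.

Step 11
Reactants: 18 (1R,4S,5S)-7,7-ethylenedioxy-10-methylidene hydroazulene
Product: 19 (1R,4S,5S,10R)-10α,14-epoxide of 18 (oxirane oxygen cis to H-1)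
Conditions: mCPBA, NaHCO3, CH2Cl2, 0 °C
Reagents that add atoms: 3-chloroperoxybenzoic acid, OOC(=O)c1cccc(Cl)c1
Why: Prilezhaev epoxidation of the exocyclic alkene, expected from the α face (the side of the axial H-1, the β face being screened by the C1–C2 bond and the β-oriented C4 side chain) by analogy with trans-fused 10(14)-methylene hydroazulenes, which places the oxygen α and fixes C10.

Step 12
Reactants: 19 (1R,4S,5S,10R)-10α,14-epoxide of 18
Product: 21 (1R,4S,5S,10R)-10-hydroxy-4,10-dimethyl-4-[(1R)-3-methyl-1-(2,4,6-trimethoxyphenyl)butyl]perhydroazulen-7-one, via hydroxy ketal 20 (not isolated)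
Conditions: LiAlH4, THF, 0 °C to rt; then 1 M HCl, THF, rt
Reagents that add atoms: water, O
Why: Hydride opens the 1,1-disubstituted epoxide at its primary carbon (SN2), giving the tertiary alcohol with the C10–O bond intact (10α-OH, 10β-CH3), and the dilute-acid work-up hydrolyses the dioxolane while leaving the tertiary alcohol in place.

Step 13
Reactants: 21 (1R,4S,5S,10R)-10-hydroxy-4,10-dimethyl-4-[(1R)-3-methyl-1-(2,4,6-trimethoxyphenyl)butyl]perhydroazulen-7-one
Product: 22 enol triflate of 21 (C7=C8, triflate on C7)
Conditions: KN(SiMe3)2 (2.3 equiv), THF, −78 °C; PhNTf2, −78 to 0 °C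
Reagents that add atoms: N-phenylbis(trifluoromethanesulfonimide), O=S(=O)(N(c1ccccc1)S(=O)(=O)C(F)(F)F)C(F)(F)F
Why: Kinetic deprotonation of the ketone at C8 (the α-methylene remote from the ring fusion) and O-sulfonylation of the enolate with PhNTf2 give the enol triflate, the hindered tertiary alkoxide not being sulfonylated and any transannular hemiketal opening under the basic conditions, while a minor C6 enol triflate would converge on 25 in step 15.

Step 14
Reactants: 22 enol triflate of 21
Product: 24 7-acetyl-7(8)-ene (conjugated methyl ketone, 10α-OH), via 1-ethoxyvinyl diene 23 (not isolated)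
Conditions: Bu3SnC(OEt)=CH2, Pd(PPh3)4 (5 mol%), LiCl, THF, 65 °C; then 1 M HCl, rt
Reagents that add atoms: tributyl(1-ethoxyvinyl)stannane, CCOC(=C)[Sn](CCCC)(CCCC)CCCC; water, O
Why: Stille coupling of the enol triflate with the acetyl-anion equivalent followed by hydrolysis of the enol ether installs the conjugated methyl ketone, that is both carbons still missing at C7.

Step 15
Reactants: 24 7-acetyl-7(8)-ene
Product: 25 1-[(1R,4S,5S,7R,10R)-10-hydroxy-4,10-dimethyl-4-[(1R)-3-methyl-1-(2,4,6-trimethoxyphenyl)butyl]perhydroazulen-7-yl]ethan-1-one (7β-acetyl)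
Conditions: H2 (1 atm), [Ir(cod)(PCy3)(py)]PF6 (10 mol%), CH2Cl2, rt
Reagents that add atoms: none
Why: Hydroxyl-directed hydrogenation: the cationic iridium catalyst binds the homoallylic 10α-hydroxyl and delivers both hydrogens to the α face of the C7=C8 bond, so that H-7 ends cis to the hydroxyl and the acetyl group β (7R).

Step 16
Reactants: 25 7β-acetyl compound
Product: 26 (1R,4S,5S,7R,10R)-4,10-dimethyl-7-(prop-1-en-2-yl)-4-[(1R)-3-methyl-1-(2,4,6-trimethoxyphenyl)butyl]perhydroazulen-10-ol
Conditions: Zn, CH2Br2, TiCl4, THF/CH2Cl2, 0 °C to rt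
Reagents that add atoms: dibromomethane, BrCBr
Why: Lombardo methylenation with the non-basic zinc–titanium methylene reagent converts the methyl ketone into the isopropenyl group without epimerising the enolisable C7 centre and tolerates the free tertiary alcohol.

Step 17
Reactants: 26 (1R,4S,5S,7R,10R)-4,10-dimethyl-7-(prop-1-en-2-yl)-4-[(1R)-3-methyl-1-(2,4,6-trimethoxyphenyl)butyl]perhydroazulen-10-ol
Product: 28 2,4,6-trimethoxy-5-{(1R)-1-[(1R,4S,5S,7R,10R)-10-hydroxy-4,10-dimethyl-7-(prop-1-en-2-yl)perhydroazulen-4-yl]-3-methylbutyl}benzene-1,3-dicarbaldehyde, via monoformyl α-amino alkoxide 27 (not isolated)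
Conditions: n-BuLi (2.2 equiv), THF, 0 °C; DMF (1.1 equiv), −78 to 0 °C; n-BuLi (1.5 equiv), 0 °C to rt; DMF, −78 °C to rt; H2O
Reagents that add atoms: N,N-dimethylformamide, CN(C)C=O
Why: Directed ortho-metalation: after deprotonation of the alcohol the aryl position between two methoxy groups is lithiated and formylated with DMF, the resulting α-amino alkoxide 27 protects the first formyl group in situ while the second, equally activated position is lithiated and formylated, and the base-only conditions spare the tertiary alcohol and the isopropenyl group that Lewis-acidic formylations would destroy.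

Step 18
Reactants: 28 trimethyl ether dialdehyde
Product: 29 CNP0594576.1, 2,4,6-trihydroxy-5-{(1R)-1-[(1R,4S,5S,7R,10R)-10-hydroxy-4,10-dimethyl-7-(prop-1-en-2-yl)perhydroazulen-4-yl]-3-methylbutyl}benzene-1,3-dicarbaldehyde
Conditions: p-TolSLi (from p-TolSH, n-BuLi; 10 equiv), HMPA, toluene, 110 °C; then 1 M HCl, 0 °C
Reagents that add atoms: none
Why: Nucleophilic demethylation: the arenethiolate attacks the three O-methyl groups in SN2 fashion, each methoxy being activated by an ortho or para formyl group, under basic conditions that leave the acid-sensitive tertiary alcohol, the isopropenyl group and all stereocentres untouched, and acidification liberates the triphenol.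

**Compound list**
1 | 1,3,5-trimethoxybenzene | COc1cc(OC)cc(OC)c1 | starting material
2 | 3-methylbutanal (isovaleraldehyde) | CC(C)CC=O | starting material
3 | 2,4,6-trimethoxyphenyllithium | [Li]c1c(OC)cc(OC)cc1OC | intermediate
4 | rac-3-methyl-1-(2,4,6-trimethoxyphenyl)butan-1-ol | CC(C)CC(O)c1c(OC)cc(OC)cc1OC | intermediate
5 | 2-methylcyclopentane-1,3-dione | CC1C(=O)CCC1=O | starting material
6 | rac-2-methyl-2-[3-methyl-1-(2,4,6-trimethoxyphenyl)butyl]cyclopentane-1,3-dione | CC(C)CC(c1c(OC)cc(OC)cc1OC)C1(C)C(=O)CCC1=O | intermediate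
7 | (2S,3S)-3-hydroxy-2-methyl-2-[(1S)-3-methyl-1-(2,4,6-trimethoxyphenyl)butyl]cyclopentan-1-one (OH cis to the benzylic branch) | O=C1CC[C@H](O)[C@]1(C)[C@@H](CC(C)C)c1c(OC)cc(OC)cc1OC | intermediate
8 | O-{(1S,2S)-2-methyl-2-[(1S)-3-methyl-1-(2,4,6-trimethoxyphenyl)butyl]-3-oxocyclopentyl} 1H-imidazole-1-carbothioate | O=C1CC[C@H](OC(=S)n2ccnc2)[C@]1(C)[C@@H](CC(C)C)c1c(OC)cc(OC)cc1OC | intermediate
9 | (2R)-2-methyl-2-[(1S)-3-methyl-1-(2,4,6-trimethoxyphenyl)butyl]cyclopentan-1-one | O=C1CCC[C@]1(C)[C@@H](CC(C)C)c1c(OC)cc(OC)cc1OC | intermediate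
10 | (E)-4-methylbenzenesulfonylhydrazone of 9 (NHTs anti to the quaternary carbon) | Cc1ccc(cc1)S(=O)(=O)N/N=C1\CCC[C@]1(C)[C@@H](CC(C)C)c1c(OC)cc(OC)cc1OC | intermediate
11 | cyclopentenyllithium from 10 (lithium on C5, configuration as in 12) | [Li]C1=CCC[C@]1(C)[C@@H](CC(C)C)c1c(OC)cc(OC)cc1OC | intermediate
12 | (3S)-3-methyl-3-[(1R)-3-methyl-1-(2,4,6-trimethoxyphenyl)butyl]cyclopent-1-ene | C1C[C@](C)([C@@H](CC(C)C)c2c(OC)cc(OC)cc2OC)C=C1 | intermediate
13 | cyclopentane-1,3-dione (reacts as 3-hydroxycyclopent-2-en-1-one) | O=C1CCC(=O)C1 | starting material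
14 | cis-anti-cis cyclobutanol photoadduct (C1–C10 and C5–C6 formed on the α face, OH on C10, ketone at C7) | O[C@]12CCC(=O)[C@H]1[C@H]3[C@@H]2CC[C@]3(C)[C@@H](CC(C)C)c4c(OC)cc(OC)cc4OC | intermediate
15 | cis-fused (1S,4S,5S)-4-methyl-4-[(1R)-3-methyl-1-(2,4,6-trimethoxyphenyl)butyl]perhydroazulene-7,10-dione | O=C1CCC(=O)[C@H]2CC[C@](C)([C@@H](CC(C)C)c3c(OC)cc(OC)cc3OC)[C@H]2C1 | intermediate
16 | trans-fused (1R,4S,5S)-4-methyl-4-[(1R)-3-methyl-1-(2,4,6-trimethoxyphenyl)butyl]perhydroazulene-7,10-dione (H-1 α, H-5 β) | O=C1CCC(=O)[C@@H]2CC[C@](C)([C@@H](CC(C)C)c3c(OC)cc(OC)cc3OC)[C@H]2C1 | intermediate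
17 | 7-(ethylene ketal) of 16, (1R,4S,5S), C10 ketone free | O1CCOC12CCC(=O)[C@@H]3CC[C@](C)([C@@H](CC(C)C)c4c(OC)cc(OC)cc4OC)[C@H]3C2 | intermediate
18 | (1R,4S,5S)-7,7-ethylenedioxy-10-methylidene hydroazulene | O1CCOC12CCC(=C)[C@@H]3CC[C@](C)([C@@H](CC(C)C)c4c(OC)cc(OC)cc4OC)[C@H]3C2 | intermediate
19 | (1R,4S,5S,10R)-10α,14-epoxide of 18 (oxygen cis to H-1) | O1CCOC12CC[C@@]5(OC5)[C@@H]3CC[C@](C)([C@@H](CC(C)C)c4c(OC)cc(OC)cc4OC)[C@H]3C2 | intermediate
20 | (1R,4S,5S,10R)-7,7-ethylenedioxy-4,10-dimethyl hydroazulen-10-ol (10α-OH, 10β-CH3) | O1CCOC12CC[C@@](C)(O)[C@@H]3CC[C@](C)([C@@H](CC(C)C)c4c(OC)cc(OC)cc4OC)[C@H]3C2 | intermediate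
21 | (1R,4S,5S,10R)-10-hydroxy-4,10-dimethyl-4-[(1R)-3-methyl-1-(2,4,6-trimethoxyphenyl)butyl]perhydroazulen-7-one | O=C1CC[C@@](C)(O)[C@@H]2CC[C@](C)([C@@H](CC(C)C)c3c(OC)cc(OC)cc3OC)[C@H]2C1 | intermediate
22 | enol triflate of 21 (C7=C8, OTf on C7) | O=S(=O)(OC1=CC[C@@](C)(O)[C@@H]2CC[C@](C)([C@@H](CC(C)C)c3c(OC)cc(OC)cc3OC)[C@H]2C1)C(F)(F)F | intermediate
23 | 7-(1-ethoxyvinyl)-7(8)-ene | CCOC(=C)C1=CC[C@@](C)(O)[C@@H]2CC[C@](C)([C@@H](CC(C)C)c3c(OC)cc(OC)cc3OC)[C@H]2C1 | intermediate
24 | 7-acetyl-7(8)-ene (conjugated methyl ketone, 10α-OH) | CC(=O)C1=CC[C@@](C)(O)[C@@H]2CC[C@](C)([C@@H](CC(C)C)c3c(OC)cc(OC)cc3OC)[C@H]2C1 | intermediate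
25 | (1R,4S,5S,7R,10R)-7β-acetyl-10α-hydroxy compound | CC(=O)[C@@H]1CC[C@@](C)(O)[C@@H]2CC[C@](C)([C@@H](CC(C)C)c3c(OC)cc(OC)cc3OC)[C@H]2C1 | intermediate
26 | (1R,4S,5S,7R,10R)-4,10-dimethyl-7-(prop-1-en-2-yl)-4-[(1R)-3-methyl-1-(2,4,6-trimethoxyphenyl)butyl]perhydroazulen-10-ol | C=C(C)[C@@H]1CC[C@@](C)(O)[C@@H]2CC[C@](C)([C@@H](CC(C)C)c3c(OC)cc(OC)cc3OC)[C@H]2C1 | intermediate
27 | dilithium salt: 10-O-lithio-26 bearing one aryl CH(OLi)NMe2 group (either configuration at the aminal carbon) | C=C(C)[C@@H]1CC[C@@](C)(O[Li])[C@@H]2CC[C@](C)([C@@H](CC(C)C)c3c(OC)c(C(O[Li])N(C)C)c(OC)cc3OC)[C@H]2C1 | intermediate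
28 | 2,4,6-trimethoxy-5-{(1R)-1-[(1R,4S,5S,7R,10R)-10-hydroxy-4,10-dimethyl-7-(prop-1-en-2-yl)perhydroazulen-4-yl]-3-methylbutyl}benzene-1,3-dicarbaldehyde | C=C(C)[C@@H]1CC[C@@](C)(O)[C@@H]2CC[C@](C)([C@@H](CC(C)C)c3c(OC)c(C=O)c(OC)c(C=O)c3OC)[C@H]2C1 | intermediate
29 | CNP0594576.1, 2,4,6-trihydroxy analogue of 28 | C=C(C)[C@@H]1CC[C@@](C)(O)[C@@H]2CC[C@](C)([C@@H](CC(C)C)c3c(O)c(C=O)c(O)c(C=O)c3O)[C@H]2C1 | target

**Totals**
Total step count: 18. Longest linear sequence: 18 steps (from 1 and 2; 5 and 13 enter as commercial reagents).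

**Steps most likely to fail**

Step 8. The cycloaddition may take the reversed orientation (CH terminus of the enol bonding to C1), or the short-lived excited enol may be deactivated before it meets the hindered alkene while the diketone already formed is degraded by continued irradiation. The fallback sets out from 12 and 13 and returns at 16. Acetylation of 13 (AcCl, pyridine, CH2Cl2, 0 °C) gives 3-acetoxycyclopent-2-en-1-one F1, a longer-lived enone chromophore whose bulkier β-carbon should sharpen the steric preference for bonding to C1. Irradiation of F1 with 12 (> 300 nm, CH2Cl2) should give the stable cyclobutyl acetate F2, which can be purified and freed from any regioisomer by chromatography. K2CO3 in MeOH then removes the acetyl group, and the liberated cyclobutanol 14 fragments and equilibrates through 15 to 16. This is the two-stage enol-ester form of the same ring expansion, with the photochemical and fragmentation events separated; it does not by itself remove the orientation risk.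

Step 15. Hydrogen may be delivered without prior binding of the tertiary hydroxyl (poor facial selectivity), or the conjugated trisubstituted alkene may resist the cationic iridium catalyst. The fallback sets out from 21, bypasses steps 13–15 and returns at 25. Reductive cyanation of the C7 ketone of 21 with TosMIC (KOtBu, DME/EtOH, 0 °C to rt) should give the C7 nitrile as a mixture that equilibrates at the α-cyano centre under the basic conditions. The 7β-carbonitrile F3 is separated, and the 7α-epimer can be re-equilibrated with KOtBu and recycled. Addition of MeLi (Et2O, 0 °C) and mild aqueous acid work-up pass through the methyl ketimine F4, which hydrolyses to 25 without an equilibrating step at the ketone stage. This replaces catalyst-directed hydrogen delivery by thermodynamic control plus separation; the equilibrium position at C7 is not known in advance.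

Step 11. The peracid may attack the β face of the exocyclic alkene (poor or reversed facial selectivity), which would end in the C10 epimer. The fallback sets out from 17, bypasses steps 10 and 11 and returns at 21. If the β face is the open one, a methyl nucleophile should use it as well: MeLi with CeCl3 (THF, −78 °C) adds to the C10 ketone of 17 to give the 10β-methyl 10α-alkoxide, that is the alkoxide of 20, and the acidic work-up of step 12 then delivers 21. Nucleophilic methylation and epoxidation/hydride opening give opposite C10 configurations for the same face of attack, so one of the two should serve.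

**Further compounds**
F1 | step 8 | 3-acetoxycyclopent-2-en-1-one | CC(=O)OC1=CC(=O)CC1
F2 | step 8 | cyclobutyl acetate (O-acetyl derivative of 14) | CC(=O)O[C@]12CCC(=O)[C@H]1[C@H]3[C@@H]2CC[C@]3(C)[C@@H](CC(C)C)c4c(OC)cc(OC)cc4OC
F3 | step 15 | (1R,4S,5S,7R,10R)-10-hydroxy-4,10-dimethyl-4-[(1R)-3-methyl-1-(2,4,6-trimethoxyphenyl)butyl]perhydroazulene-7β-carbonitrile | N#C[C@@H]1CC[C@@](C)(O)[C@@H]2CC[C@](C)([C@@H](CC(C)C)c3c(OC)cc(OC)cc3OC)[C@H]2C1
F4 | step 15 | methyl ketimine of 25 | CC(=N)[C@@H]1CC[C@@](C)(O)[C@@H]2CC[C@](C)([C@@H](CC(C)C)c3c(OC)cc(OC)cc3OC)[C@H]2C1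
F0 | step 11 | none | none
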